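## Structural features

The target is a cis-fused decalin (ring A = C1–C5/C10, ring B = C5–C10). Ring B holds a tetrasubstituted C8=C9 alkene with a methyl group on C8, C10 is a quaternary methyl-bearing fusion carbon, and the other fusion carbon C5 (a methine) stands beside the gem-dimethyl carbon C4. C9 carries a seven-carbon chain: the C11–C12 ethano link, a trisubstituted C13=C14 alkene whose hydroxymethyl branch on C13 is cis to C15 (Z), the methylene C15, the secondary carbinol C16, and C17, which is the β-carbon of a γ-butyrolactone. The four stereocentres form two adjacent pairs, C5/C10 (4aR,8aS in ring numbering, H-5 and CH3-10 cis) and C16/C17 (16R,17S, an anti pair). Seven bonds separate the pairs, so neither can steer the other and each needs its own source of absolute configuration. The fragile part is the hydroxy lactone: the C16 hydroxyl can take over the acyl group and give the isomeric five-membered lactone, a 4-(hydroxymethyl) lactone precursor can exchange its two CH2O arms by the same acyl transfer and so racemise, and C17 is epimerisable whenever C16 is a carbonyl carbon. The real difficulty is threefold: a cis ring fusion with a quaternary C10 next to the neopentyl C4–C5 bond (a polyene cyclisation would lead to the trans-decalin), a tetrasubstituted alkene that must sit at C8=C9 only, and a Z-trisubstituted alkene far from any directing group. The key step exploits that ring B has the substitution pattern of carvone: a three-carbon branch on C5 (C4 and its two methyl groups), a methyl-bearing sp2 C8, an oxidised C9 and an α-carbon C10. Ring A then lacks only C1–C3 and the C3–C4 bond, C4 is a tertiary centre that can be ionised, and C3 can be the silicon-bearing end of a Z-vinylsilane hung on C10.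

## Logic of the disconnections

30 ⇒ 29. No skeletal bond is cut; the O–H bonds at C16 and at the C13 hydroxymethyl group are exchanged for the two O–Si bonds of a diisopropylsilylene bridge. This keeps the C16 oxygen blocked until the last step and turns the Z alkene into a ring alkene. The forward step must cleave silicon without base.

29 ⇒ 28. The C13=C14 bond is cut. Inside an eight-membered ring this alkene can only be cis, which answers the geometry question without a stereoselective olefination. The molecule falls into two halves joined only through silicon. The forward metathesis must close a medium ring onto a 1,1-disubstituted alkene and leave C8=C9 alone.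

28 ⇒ 19 + 25 + 26. Both Si–O bonds are cut. This gives a decalin half with no stereocentre outside the ring fusion and a lactone half with the C16/C17 pair. The forward step must join two different alcohols to one silicon atom in a fixed order.

25 ⇒ 22 + 23, then 22 ⇒ 21 ⇒ 20. The C15–C16 bond is cut next to the carbinol, so C17 can come from an enantiopure lactone acid and C16 from reagent control. The gain is a three-step branch from a five-carbon building block. The demand is that C17 does not epimerise at the aldehyde stage and that no base touches 21 or 25.

19 ⇒ 16 + 17, then 16 ⇒ 14 + 15. The C12–C13 bond (sp3–sp2) and the C9–C11 bond (sp2–sp2) are cut, each next to an alkene, so that commercial two- and three-carbon units supply C11–C12 and C13 with its methylene and CH2OH. The decalin is reduced to a single enol triflate. The forward steps need hydroboration of the vinyl group only and coupling at a hindered triflate.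

14 ⇒ 12 ⇒ 11. The C9–O bond is traced to a ketone; because C10 is quaternary the ketone enolises only towards C8, which fixes the alkene position. The two ring alkenes of 11 are construction residues (C7=C8 from the starting enone, C2=C3 from the ring closure) and are removed by hydrogenation, which creates no lasting stereocentre.

11 ⇒ 10. The C3–C4 bond is cut, which opens ring A and leaves a monocyclic ring B with every substituent of the decalin in place. The cut is made here because C4 is tertiary (an easily formed cation) and C3 can carry silicon, which guarantees where the new bond and the residual alkene end up. The forward step must capture the cation at C3 faster than it loses a proton.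

10 ⇒ 9 ⇒ 6 + 7 ⇒ 4 + 3. The C4–Cl bond, the C10–CH3 bond and the C10–C1 bond are cut in turn, which leads back to the chiral-pool ring B. The order is dictated by stereochemistry: the second electrophile enters anti to the C5 branch, so the C1–C3 arm must be attached first and the methyl group second for the arm and C4 to stand cis. The demand is face selectivity with a small electrophile and an acid step that spares the vinylsilane.

3 ⇒ 2 ⇒ 1. The C–Br bond and the Z alkene are traced to a silylated propargyl alcohol. The forward steps need cis semi-reduction and a bromination that does not scramble the geometry.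

## Other disconnections considered

Alternative 1: The cut is the C16–C17 bond, with C17 and both lactone arms traced to furan A2 and C16–C13 to 4-(tert-butyldimethylsilyloxy)butanal A1.
- Forward step: irradiation of A1 in A2 would join the carbonyl carbon to C3 of A2 and the carbonyl oxygen to C2 (Paternò–Büchi [2+2]) and give the exo oxetane A3; hydrolysis of its acetal then exposes an anti β-hydroxy dialdehyde.
- In its favour: one reagent-free step from two cheap achiral compounds makes the C16–C17 bond and sets the anti relation through the inherent exo preference of the cycloaddition.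
- Against it here: A3 forms as a racemate, so a resolution or a diastereomer separation after union with the enantiopure decalin is needed. The two aldehyde-level carbons that hydrolysis frees on C17 must be moved in opposite redox directions (one down to the lactone CH2O, one up to the lactone carbonyl). A1 brings C14 as a saturated CH2 and C13 as a CH2O carbon, so the C13=C14 alkene, its hydroxymethyl branch and the C12–C13 bond stay unsolved. The decalin is not addressed.
- Comparison: on relative control of C16/C17 the alternative is the better of the two, since the chosen plan depends on reagent control over an epimerisable aldehyde (step 13). On absolute configuration the chosen plan is better (C17 from 20, C16 from 23). Locally one photochemical step stands against three ground-state steps (11–13), but the redox adjustments, the resolution and the missing alkene would make the whole route longer than the chosen 16 steps.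

Alternative 2: The cut is the C13=C14 alkene.
- Forward step: the acyclic mixed silyl diether A4 (the same compound as 28) with second-generation Grubbs catalyst RuCl2(=CHPh)(PCy3)(H2IMes) would close to the eight-membered cyclic silyl diether A5 (the same compound as 29).
- In its favour: the ring enforces the cis alkene, the union is convergent and late, and both hydroxyls stay masked.
- Against it here: as the step that defines the plan it leaves ring A, the cis fusion and the quaternary C10, which are the harder problem, to an unspecified synthesis. Closing an eight-membered ring onto a 1,1-disubstituted alkene is entropically costly.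
- Comparison: for the side chain the alternative is the equal of the chosen plan, because the chosen plan uses this very closure as step 15; structure, mechanism and step count of the endgame are identical. The difference is only where the strategic weight lies. The chosen plan puts it on the step that creates ring A, because that choice fixes the starting material and both ring-fusion centres.

Alternative 3: The cut is the pair of bonds C5–C10 and C6–C7.
- Forward step: the triene imide A6 (tether cis to C8 across C9=C10) with Me2AlCl would undergo an intramolecular Diels–Alder reaction to the cis-fused octalin imide A7.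
- In its favour: both rings, two C–C bonds and the C5/C10 pair (plus C6) form in one step from an open chain, the auxiliary sets the absolute configuration without recourse to the chiral pool, and the C8=C9 alkene appears in the right place by itself. On bonds and rings per step and on alkene placement the alternative is the better of the two.
- Against it here: the diene is substituted on every carbon except C7, and its C10 terminus carries both a methyl group and the tether. The s-cis conformer is therefore strained, and the C5–C10 bond must join a fully substituted diene terminus to a dienophile carbon that is neopentyl. A stereodefined tetrasubstituted C9=C10 in A6 is itself a multi-step problem. The activating acyl group on C6 is absent from the target and must be excised. C11 arrives as a single oxygenated carbon, so C12 onwards still needs an sp3–sp3 coupling at an allylic position.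
- Comparison: the chosen plan builds less in its key step (one ring, one bond, no stereocentre) but takes ring B, C5 and all their substituents ready-made from 4, sets C10 by a simple alkylation and has no traceless activating group to remove. Both key steps are Lewis-acid mediated and congested around C4–C5/C10; the cationic closure makes its bond at the unhindered C3 terminus and not at C10. In step count the extra steps for the diene and for deleting the C6 acyl group would offset the gain of the cycloaddition.

Key step: step 6

Remarks on the chemistry (one line each):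
- Atom numbers C1–C17 are those of the target skeleton in every compound.
- 20 and 23 are taken as purchasable single enantiomers.
- 6 and 12 are carried as epimer mixtures at the one centre (C10, C8) that the next step planarises.
- The configurations of 10 and 11 were re-derived from 4 and from 30 and agree (H-5 and CH3-10 cis), so no structure needed correcting; only the CIP label of the untouched C5 changes (S in 4, 6 and 10, R in 9 and 11).
- The precursor design is kept and made safer by full complexation of the ketone with excess SnCl4 and by a hindered pyridine as proton trap.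

Step 1
Reactants: 1 3-(trimethylsilyl)prop-2-yn-1-ol
Product: 2 (Z)-3-(trimethylsilyl)prop-2-en-1-ol
Conditions: H2 (1 atm), nickel boride (Ni2B) from Ni(OAc)2·4H2O and NaBH4, ethylenediamine, EtOH, rt
Reagents that add atoms: none
Why: Catalytic cis-semihydrogenation of an alkyne: both hydrogens are delivered from the nickel boride surface to one face of the triple bond, so the Z-vinylsilane should result, and ethylenediamine slows further reduction of the alkene.

Step 2
Reactants: 2 (Z)-3-(trimethylsilyl)prop-2-en-1-ol
Product: 3 (Z)-(3-bromoprop-1-en-1-yl)trimethylsilane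
Conditions: CBr4, PPh3, CH2Cl2, 0 °C
Reagents that add atoms: carbon tetrabromide, BrC(Br)(Br)Br
Why: Appel reaction: the alkoxyphosphonium ion is displaced by bromide at the primary allylic carbon under neutral conditions, which should leave the Z geometry and the C–Si bond intact.

Step 3
Reactants: 4 (S)-carvone; 3 (Z)-(3-bromoprop-1-en-1-yl)trimethylsilane
Product: 6 (5S)-2-methyl-5-(prop-1-en-2-yl)-6-[(Z)-3-(trimethylsilyl)prop-2-en-1-yl]cyclohex-2-en-1-one as a mixture of epimers at ring C6 (skeleton C10), via lithium dienolate 5 (not isolated)
Conditions: LiN(iPr)2, THF, −78 °C; then 3, −78 → 0 °C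
Reagents that add atoms: (Z)-(3-bromoprop-1-en-1-yl)trimethylsilane 3, C[Si](C)(C)/C=C\CBr
Why: LiN(iPr)2 removes the kinetically most accessible α′-proton at C10 and gives the cross-conjugated dienolate 5, which is C-alkylated by the allylic bromide in an SN2 reaction (enolate alkylation); C5 is untouched, and the mixture at C10 does not matter because this centre is planarised again in step 4.

Step 4
Reactants: 6 the C10 epimer mixture from step 3; 7 iodomethane
Product: 9 (5R,6S)-2,6-dimethyl-5-(prop-1-en-2-yl)-6-[(Z)-3-(trimethylsilyl)prop-2-en-1-yl]cyclohex-2-en-1-one, via lithium enolate 8 (not isolated)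
Conditions: LiN(iPr)2, THF, −78 → 0 °C; then MeI, DMPU, −78 → −20 °C
Reagents that add atoms: iodomethane 7, CI
Why: Enolate alkylation with 1,2-induction: the tetrasubstituted enolate 8 is attacked by MeI on the face anti to the isopropenyl group on the neighbouring C5, so the methyl group ends trans and the silylallyl arm cis to that group, which sets C10 (S) and with it the later cis ring fusion; DMPU speeds C-alkylation of the hindered enolate.

Step 5
Reactants: 9 (5R,6S)-2,6-dimethyl-5-(prop-1-en-2-yl)-6-[(Z)-3-(trimethylsilyl)prop-2-en-1-yl]cyclohex-2-en-1-one
Product: 10 (5S,6S)-5-(2-chloropropan-2-yl)-2,6-dimethyl-6-[(Z)-3-(trimethylsilyl)prop-2-en-1-yl]cyclohex-2-en-1-one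
Conditions: HCl (g), CH2Cl2, −40 → −20 °C
Reagents that add atoms: hydrogen chloride, Cl
Why: Markovnikov hydrochlorination: the 1,1-disubstituted alkene is the most basic π bond (the enone alkene is deactivated, the vinylsilane is less readily protonated at low temperature), its tertiary cation collapses with chloride in the ion pair, and any material that cyclises already at this stage is 11 and is not lost.

Step 6
Reactants: 10 (5S,6S)-5-(2-chloropropan-2-yl)-2,6-dimethyl-6-[(Z)-3-(trimethylsilyl)prop-2-en-1-yl]cyclohex-2-en-1-one
Product: 11 (4aR,8aS)-2,5,5,8a-tetramethyl-4a,5,8,8a-tetrahydronaphthalen-1(4H)-one (cis-fused dienone with C2=C3 and C7=C8)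
Conditions: SnCl4 (1.5 equiv), 2,6-di-tert-butyl-4-methylpyridine (0.2 equiv), CH2Cl2, −78 → −20 °C
Reagents that add atoms: none
Why: SnCl4 abstracts chloride from C4 and gives the tertiary cation as an ion pair, while the excess ties up the C9 carbonyl oxygen so that it cannot trap the cation. The Z-vinylsilane attacks through its silicon-bearing carbon C3 (ipso attack), which forms C3–C4 and places the positive charge on C2, β to silicon and stabilised by the C–Si σ bond; chloride then removes Me3Si and leaves the C2=C3 alkene. The closest known reaction type is the vinylsilane-terminated cation–olefin cyclisation, an electrophilic ipso substitution of a vinylsilane by a tert-alkyl cation. Ring A closes in the 6-endo mode with respect to the vinylsilane π bond, since both C2 and C3 become ring members. No stereocentre is created: C5 comes unchanged from 4 and C10 was fixed in step 4, and because the C1–C3 arm and C4 stand cis on ring B the new ring can only be cis-fused. The selectivity that the step needs is regiochemical, C3 against C2: attack at C2 would close a five-membered ring and leave an α-silyl cation without β-stabilisation, so the β-silicon effect secures attack at C3. The Z geometry puts silicon on the tether side of the alkene, so that substitution with retention gives the cis alkene that a six-membered ring requires. Loss of a proton from the cation and protodesilylation by traces of HCl are the competing paths, held back by the low temperature and by the hindered pyridine, which scavenges protons without binding SnCl4.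

Step 7
Reactants: 11 (4aR,8aS)-2,5,5,8a-tetramethyl-4a,5,8,8a-tetrahydronaphthalen-1(4H)-one
Product: 12 (4aR,8aS)-2,5,5,8a-tetramethyloctahydronaphthalen-1(2H)-one as a mixture of epimers at ring C2 (skeleton C8)
Conditions: H2 (1 atm), Pd/C, EtOAc, rt
Reagents that add atoms: none
Why: Heterogeneous catalytic hydrogenation saturates the disubstituted C2=C3 alkene and the C7=C8 enone alkene; C5 and C10 carry no exchangeable hydrogen under these conditions, and the new C8 centre is removed again in step 8.

Step 8
Reactants: 12 (4aR,8aS)-2,5,5,8a-tetramethyloctahydronaphthalen-1(2H)-one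
Product: 14 (4aR,8aS)-2,5,5,8a-tetramethyl-3,4,4a,5,6,7,8,8a-octahydronaphthalen-1-yl trifluoromethanesulfonate, via potassium enolate 13 (not isolated)
Conditions: KN(SiMe3)2, THF, −78 → 0 °C; then PhNTf2, −78 °C → rt
Reagents that add atoms: N-phenylbis(trifluoromethanesulfonimide), O=S(=O)(N(c1ccccc1)S(=O)(=O)C(F)(F)F)C(F)(F)F
Why: Enol triflate formation: C10 is quaternary, so the ketone can enolise only towards C8 and the potassium enolate 13 is O-sulfonylated by PhNTf2 to a single regioisomer, as with other 2,2,6-trisubstituted cyclohexanones.

Step 9
Reactants: 14 the enol triflate from step 8; 15 tributyl(vinyl)stannane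
Product: 16 (4aR,8aS)-1-ethenyl-2,5,5,8a-tetramethyl-3,4,4a,5,6,7,8,8a-octahydronaphthalene
Conditions: Pd(PPh3)4 (5 mol%), LiCl, THF, reflux
Reagents that add atoms: tributyl(vinyl)stannane 15, C=C[Sn](CCCC)(CCCC)CCCC
Why: Stille coupling of an enol triflate with a vinylstannane; LiCl turns the vinylpalladium triflate into the chloride that transmetallates, and hindered 2,6,6-trisubstituted cyclohexenyl triflates are established partners.

Step 10
Reactants: 16 the diene from step 9; 17 2-bromoprop-2-en-1-ol
Product: 19 2-methylidene-4-[(4aR,8aS)-2,5,5,8a-tetramethyl-3,4,4a,5,6,7,8,8a-octahydronaphthalen-1-yl]butan-1-ol, via B-alkyl-9-borabicyclononane 18 (not isolated)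
Conditions: 9-BBN-H, THF, 0 °C → rt; then 17, PdCl2(dppf) (5 mol%), AsPh3, Cs2CO3, DMF/H2O, rt → 50 °C
Reagents that add atoms: 2-bromoprop-2-en-1-ol 17, OCC(Br)=C
Why: 9-BBN adds to the monosubstituted vinyl group with boron on the terminal C12 (the tetrasubstituted alkene is inert and the hindered diene is twisted out of conjugation), and the B-alkyl Suzuki–Miyaura coupling of 18 with the vinyl bromide forms C12–C13 and delivers the 1,1-disubstituted alkene together with the free CH2OH.

Step 11
Reactants: 20 (S)-paraconic acid [(3S)-5-oxooxolane-3-carboxylic acid]
Product: 21 (4R)-4-(hydroxymethyl)oxolan-2-one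
Conditions: BH3·SMe2, THF, 0 °C → rt; then MeOH
Reagents that add atoms: none
Why: Borane reduces a carboxylic acid through its acyloxyborane much faster than a lactone, so only the CO2H group is reduced; the stereocentre is not involved, and base is avoided throughout because acyl transfer between the two CH2O arms of 21 would erode its enantiomeric purity.

Step 12
Reactants: 21 (4R)-4-(hydroxymethyl)oxolan-2-one
Product: 22 (3S)-5-oxooxolane-3-carbaldehyde
Conditions: Dess–Martin periodinane, CH2Cl2, 0 °C → rt; used crude
Reagents that add atoms: none
Why: Dess–Martin oxidation of a primary alcohol to the aldehyde under neutral, non-basic conditions; 22 is used at once and cold so that enolisation at C17 cannot set in.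

Step 13
Reactants: 22 (3S)-5-oxooxolane-3-carbaldehyde; 23 (+)-B-allyldiisopinocampheylborane (the reagent derived from (−)-α-pinene)
Product: 25 (4S)-4-[(1R)-1-hydroxybut-3-en-1-yl]oxolan-2-one, via diisopinocampheylborinate 24 (not isolated)
Conditions: 23, Et2O, −78 °C; then pH 7 phosphate buffer, MeOH, 30% H2O2, 0 °C
Reagents that add atoms: (+)-B-allyldiisopinocampheylborane 23, C=CCB([C@H]1C[C@H]2C[C@@H]([C@@H]1C)C2(C)C)[C@H]1C[C@H]2C[C@@H]([C@@H]1C)C2(C)C
Why: Brown allylation through a chair-like six-membered transition state: the borane from (−)-α-pinene delivers the allyl group to the Re face of the formyl group and so sets C16 (R) under reagent control at a temperature at which 22 does not epimerise; the buffered oxidative work-up cleaves the B–O bond of 24 without opening or transposing the lactone.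

Step 14
Reactants: 25 (4S)-4-[(1R)-1-hydroxybut-3-en-1-yl]oxolan-2-one; 26 dichlorodiisopropylsilane; 19 the allylic alcohol from step 10
Product: 28 diisopropylsilylene diether that links the C16 oxygen of 25 to the CH2O group of 19, via chlorosilyl ether 27 (not isolated)
Conditions: 25, iPr2SiCl2 (3 equiv), imidazole, CH2Cl2, 0 °C; excess iPr2SiCl2 evaporated; then 19, imidazole, CH2Cl2, rt
Reagents that add atoms: dichlorodiisopropylsilane 26, CC(C)[Si](Cl)(Cl)C(C)C
Why: Stepwise silyl ether formation (temporary silicon tether): the hindered secondary alcohol 25 reacts once with excess iPr2SiCl2 because the two isopropyl groups retard a second substitution, and the remaining Si–Cl bond of 27 is then displaced by the primary allylic alcohol 19 to give the unsymmetrical bis-alkoxysilane.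

Step 15
Reactants: 28 the mixed diisopropylsilylene diether from step 14
Product: 29 cyclic diisopropylsilylene diether of the target (2,2-diisopropyl-1,3-dioxa-2-silacyclooct-5-ene ring with the cis ring alkene C13=C14)
Conditions: second-generation Grubbs catalyst RuCl2(=CHPh)(PCy3)(H2IMes) (10 mol%), CH2Cl2 (2 mM), reflux
Reagents that add atoms: none
Why: Ring-closing olefin metathesis: the ruthenium carbene forms at the monosubstituted C14 alkene and closes onto the 1,1-disubstituted C13 alkene with loss of ethene; an eight-membered ring can only hold a cis ring alkene, so the CH2O group and C15 end cis (Z), and the tetrasubstituted C8=C9 alkene is too hindered to take part.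

Step 16
Reactants: 29 the cyclic silyl diether from step 15
Product: 30 (4S)-4-[(1R,3Z)-1-hydroxy-4-(hydroxymethyl)-6-[(4aR,8aS)-2,5,5,8a-tetramethyl-3,4,4a,5,6,7,8,8a-octahydronaphthalen-1-yl]hex-3-en-1-yl]oxolan-2-one
Conditions: HF·pyridine, pyridine, THF, 0 °C → rt
Reagents that add atoms: none
Why: Fluoride-mediated cleavage of both Si–O bonds, driven by the strength of the Si–F bond; the pyridine-buffered, weakly acidic medium generates no alkoxide, so the freed C16 hydroxyl should not transfer the lactone acyl group.

Compound list

1 | 3-(trimethylsilyl)prop-2-yn-1-ol | C[Si](C)(C)C#CCO | starting material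
2 | (Z)-3-(trimethylsilyl)prop-2-en-1-ol | C[Si](C)(C)/C=C\CO | intermediate
3 | (Z)-(3-bromoprop-1-en-1-yl)trimethylsilane | C[Si](C)(C)/C=C\CBr | intermediate
4 | (S)-carvone | CC1=CC[C@@H](CC1=O)C(C)=C | starting material
5 | lithium dienolate of 4 (O–Li on C9, C9=C10; not isolated) | CC1=CC[C@@H](C=C1O[Li])C(C)=C | intermediate
6 | (5S)-2-methyl-5-(prop-1-en-2-yl)-6-[(Z)-3-(trimethylsilyl)prop-2-en-1-yl]cyclohex-2-en-1-one, C10 epimer mixture | CC1=CC[C@H](C(C)=C)C(C/C=C\[Si](C)(C)C)C1=O | intermediate
7 | iodomethane | CI | starting material
8 | lithium enolate of 6 (C9=C10; not isolated) | CC1=CC[C@H](C(C)=C)C(C/C=C\[Si](C)(C)C)=C1O[Li] | intermediate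
9 | (5R,6S)-2,6-dimethyl-5-(prop-1-en-2-yl)-6-[(Z)-3-(trimethylsilyl)prop-2-en-1-yl]cyclohex-2-en-1-one | CC1=CC[C@H](C(C)=C)[C@](C)(C/C=C\[Si](C)(C)C)C1=O | intermediate
10 | (5S,6S)-5-(2-chloropropan-2-yl)-2,6-dimethyl-6-[(Z)-3-(trimethylsilyl)prop-2-en-1-yl]cyclohex-2-en-1-one | CC1=CC[C@H](C(C)(C)Cl)[C@](C)(C/C=C\[Si](C)(C)C)C1=O | intermediate
11 | (4aR,8aS)-2,5,5,8a-tetramethyl-4a,5,8,8a-tetrahydronaphthalen-1(4H)-one | CC1=CC[C@@H]2C(C)(C)C=CC[C@]2(C)C1=O | intermediate
12 | (4aR,8aS)-2,5,5,8a-tetramethyloctahydronaphthalen-1(2H)-one, C8 epimer mixture | CC1CC[C@@H]2C(C)(C)CCC[C@]2(C)C1=O | intermediate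
13 | potassium enolate of 12 (C8=C9; not isolated) | CC1=C(O[K])[C@@]2(C)CCCC(C)(C)[C@H]2CC1 | intermediate
14 | (4aR,8aS)-2,5,5,8a-tetramethyl-3,4,4a,5,6,7,8,8a-octahydronaphthalen-1-yl trifluoromethanesulfonate | CC1=C(OS(=O)(=O)C(F)(F)F)[C@@]2(C)CCCC(C)(C)[C@H]2CC1 | intermediate
15 | tributyl(vinyl)stannane | C=C[Sn](CCCC)(CCCC)CCCC | starting material
16 | (4aR,8aS)-1-ethenyl-2,5,5,8a-tetramethyl-3,4,4a,5,6,7,8,8a-octahydronaphthalene | CC1=C(C=C)[C@@]2(C)CCCC(C)(C)[C@H]2CC1 | intermediate
17 | 2-bromoprop-2-en-1-ol | OCC(Br)=C | starting material
18 | 9-[2-((4aR,8aS)-2,5,5,8a-tetramethyl-3,4,4a,5,6,7,8,8a-octahydronaphthalen-1-yl)ethyl]-9-borabicyclo[3.3.1]nonane (not isolated) | CC1=C(CCB3C4CCCC3CCC4)[C@@]2(C)CCCC(C)(C)[C@H]2CC1 | intermediate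
19 | 2-methylidene-4-[(4aR,8aS)-2,5,5,8a-tetramethyl-3,4,4a,5,6,7,8,8a-octahydronaphthalen-1-yl]butan-1-ol | CC1=C(CCC(=C)CO)[C@@]2(C)CCCC(C)(C)[C@H]2CC1 | intermediate
20 | (S)-paraconic acid, (3S)-5-oxooxolane-3-carboxylic acid | OC(=O)[C@@H]1COC(=O)C1 | starting material
21 | (4R)-4-(hydroxymethyl)oxolan-2-one | OC[C@@H]1COC(=O)C1 | intermediate
22 | (3S)-5-oxooxolane-3-carbaldehyde | O=C[C@@H]1COC(=O)C1 | intermediate
23 | (+)-B-allyldiisopinocampheylborane, from (−)-α-pinene | C=CCB([C@H]1C[C@H]2C[C@@H]([C@@H]1C)C2(C)C)[C@H]1C[C@H]2C[C@@H]([C@@H]1C)C2(C)C | starting material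
24 | diisopinocampheylborinate of 25 (O–B on C16; not isolated) | C=CC[C@@H](OB([C@H]2C[C@H]3C[C@@H]([C@@H]2C)C3(C)C)[C@H]2C[C@H]3C[C@@H]([C@@H]2C)C3(C)C)[C@@H]1COC(=O)C1 | intermediate
25 | (4S)-4-[(1R)-1-hydroxybut-3-en-1-yl]oxolan-2-one | C=CC[C@@H](O)[C@@H]1COC(=O)C1 | intermediate
26 | dichlorodiisopropylsilane | CC(C)[Si](Cl)(Cl)C(C)C | starting material
27 | chlorodiisopropylsilyl ether of 25 (not isolated) | C=CC[C@@H](O[Si](Cl)(C(C)C)C(C)C)[C@@H]1COC(=O)C1 | intermediate
28 | diisopropylsilylene diether of 25 (C16–O) and 19 (CH2–O) | CC1=C(CCC(=C)CO[Si](C(C)C)(C(C)C)O[C@H](CC=C)[C@@H]3COC(=O)C3)[C@@]2(C)CCCC(C)(C)[C@H]2CC1 | intermediate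
29 | cyclic diisopropylsilylene diether of the target (eight-membered ring, Z alkene C13=C14) | CC1=C(CC/C3=C/C[C@H]([C@@H]4COC(=O)C4)O[Si](C(C)C)(C(C)C)OC3)[C@@]2(C)CCCC(C)(C)[C@H]2CC1 | intermediate
30 | (4S)-4-[(1R,3Z)-1-hydroxy-4-(hydroxymethyl)-6-[(4aR,8aS)-2,5,5,8a-tetramethyl-3,4,4a,5,6,7,8,8a-octahydronaphthalen-1-yl]hex-3-en-1-yl]oxolan-2-one | CC1=C(CC/C(=C/C[C@@H](O)[C@@H]2COC(=O)C2)CO)[C@@]2(C)CCCC(C)(C)[C@H]2CC1 | target

Total step count: 16.
Longest linear sequence: 13 steps (steps 1–10, then 14–16); the lactone branch (steps 11–13) joins at step 14.

Steps least certain to work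

Step 6 (key step). The C4 cation may lose a proton, or the vinylsilane may be protodesilylated, faster than the C3–C4 bond forms, because a vinylsilane is only a moderate π-nucleophile and the cation sits beside the quaternary C10. The fallback makes the same bond by a palladium-mediated reductive Heck closure instead of a cation. It sets out from 3 and 4. 3 would be iododesilylated with retention (N-iodosuccinimide, (CF3)2CHOH, 0 °C) to (Z)-3-bromo-1-iodoprop-1-ene F1. 4 would be alkylated with F1 (LiN(iPr)2, THF, −78 °C) to the (Z)-3-iodoallyl ketone F2 and methylated as in step 4 to the C10-quaternary iodide F3. With Pd(OAc)2, PPh3, HCO2Na, DMF, 80 °C the vinylpalladium species should insert 6-exo into the isopropenyl alkene at C4; the resulting neopentyl-type alkylpalladium has no β-hydrogen and is reduced by formate, so the former =CH2 becomes the second methyl group on C4. The fallback comes back to the route at 11.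

Step 5. Protonation of the Z-vinylsilane (loss of silicon or of the Z geometry) may compete with Markovnikov addition to the isopropenyl group, since one reagent meets both alkenes. The fallback carries silicon through the acid step as an acid-stable alkynylsilane and reveals the vinylsilane afterwards. It sets out from 4, which would be alkylated with commercial 3-bromo-1-(trimethylsilyl)prop-1-yne (LiN(iPr)2, THF, −78 °C) to the propargyl ketone F4 and methylated as in step 4 to the quaternary ketone F5. HCl in CH2Cl2 would give the tertiary chloride F6, and cis semi-hydrogenation over nickel boride (Ni2B, ethylenediamine, H2, as in step 1) would then form the Z-vinylsilane. The fallback comes back at 10.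

Step 10. Hydroboration of the hindered, twisted diene may be slow or unselective, and the sp3–sp2 transmetallation may lose out to protodeboronation or β-hydride elimination with a free hydroxyl present. The fallback moves the coupling to C9–C11 with an unhindered alkylborane and builds the methylene group by aldehyde chemistry. It sets out from 14, which would be coupled (PdCl2(dppf), Cs2CO3, DMF/H2O) with the 9-BBN adduct of 4,4-diethoxybut-1-ene F7 to the acetal F8. Mild aqueous acid (pyridinium tosylate, acetone/H2O) would free the aldehyde F9; α-methylenation (aqueous CH2O, pyrrolidine, propionic acid, iPrOH, 45 °C) would give the enal F10; and NaBH4 with CeCl3·7H2O in MeOH would reduce it 1,2. The fallback comes back at 19.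

Step 13. Enolisation of 22 may epimerise C17 before the C–C bond forms, and reagent control over an α-branched aldehyde may be incomplete, which would give C16/C17 diastereomer mixtures. The fallback avoids a free aldehyde: it sets out from 21 and reaches 25 in one step by transfer-hydrogenative (Krische-type) allylation with allyl acetate ([Ir(cod)Cl]2, the BINAP enantiomer that directs Re-face delivery, 4-chloro-3-nitrobenzoic acid, Cs2CO3 in catalytic amount, THF, 100 °C), in which 22 exists only transiently on the metal. It makes no new compound (F0). The price to weigh is possible acyl transfer in 21 under heat and base, which is why it is not the first choice.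

Step 15. Closure of the eight-membered ring onto the 1,1-disubstituted alkene may be slow, so that intermolecular metathesis of the terminal alkene to oligomers takes over. The fallback builds the Z alkene by two stereospecific cross-couplings and needs no ring. It sets out from 25 and from 18 (made from 16 as in step 10). 25 would be silylated (tBuMe2SiOTf, 2,6-lutidine, −78 °C) to the silyl ether F11 and ozonised (O3, CH2Cl2, −78 °C; PPh3) to the aldehyde F12, which CBr4/PPh3 would convert into the 1,1-dibromoalkene F13. B-alkyl Suzuki coupling with 18 (Pd(PPh3)4, Cs2CO3, DMF/H2O) should take place at the bromide trans to C15 and give the (Z)-vinyl bromide F14. Stille coupling with Bu3SnCH2OH (Pd(PPh3)4, dioxane, 90 °C) would replace the remaining bromide with retention and give the C16 silyl ether of the target F15, and HF·pyridine would remove the silyl group. The fallback comes back at 30.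

## Further compounds

F1 | step 6 | (Z)-3-bromo-1-iodoprop-1-ene | BrC/C=C\I
F2 | step 6 | (5S)-6-[(Z)-3-iodoprop-2-en-1-yl]-2-methyl-5-(prop-1-en-2-yl)cyclohex-2-en-1-one, C10 epimer mixture | CC1=CC[C@H](C(C)=C)C(C/C=C\I)C1=O
F3 | step 6 | (5R,6S)-6-[(Z)-3-iodoprop-2-en-1-yl]-2,6-dimethyl-5-(prop-1-en-2-yl)cyclohex-2-en-1-one | CC1=CC[C@H](C(C)=C)[C@](C)(C/C=C\I)C1=O
F4 | step 5 | (5S)-2-methyl-5-(prop-1-en-2-yl)-6-[3-(trimethylsilyl)prop-2-yn-1-yl]cyclohex-2-en-1-one, C10 epimer mixture | CC1=CC[C@H](C(C)=C)C(CC#C[Si](C)(C)C)C1=O
F5 | step 5 | (5R,6S)-2,6-dimethyl-5-(prop-1-en-2-yl)-6-[3-(trimethylsilyl)prop-2-yn-1-yl]cyclohex-2-en-1-one | CC1=CC[C@H](C(C)=C)[C@](C)(CC#C[Si](C)(C)C)C1=O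
F6 | step 5 | (5S,6S)-5-(2-chloropropan-2-yl)-2,6-dimethyl-6-[3-(trimethylsilyl)prop-2-yn-1-yl]cyclohex-2-en-1-one | CC1=CC[C@H](C(C)(C)Cl)[C@](C)(CC#C[Si](C)(C)C)C1=O
F7 | step 10 | 9-(4,4-diethoxybutyl)-9-borabicyclo[3.3.1]nonane | CCOC(CCCB1C2CCCC1CCC2)OCC
F8 | step 10 | 4-[(4aR,8aS)-2,5,5,8a-tetramethyl-3,4,4a,5,6,7,8,8a-octahydronaphthalen-1-yl]butanal diethyl acetal | CC1=C(CCCC(OCC)OCC)[C@@]2(C)CCCC(C)(C)[C@H]2CC1
F9 | step 10 | 4-[(4aR,8aS)-2,5,5,8a-tetramethyl-3,4,4a,5,6,7,8,8a-octahydronaphthalen-1-yl]butanal | CC1=C(CCCC=O)[C@@]2(C)CCCC(C)(C)[C@H]2CC1
F10 | step 10 | 2-methylidene-4-[(4aR,8aS)-2,5,5,8a-tetramethyl-3,4,4a,5,6,7,8,8a-octahydronaphthalen-1-yl]butanal | CC1=C(CCC(=C)C=O)[C@@]2(C)CCCC(C)(C)[C@H]2CC1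
F0 | step 13 | none | none
F11 | step 15 | (4S)-4-[(1R)-1-(tert-butyldimethylsilyloxy)but-3-en-1-yl]oxolan-2-one | C=CC[C@@H](O[Si](C)(C)C(C)(C)C)[C@@H]1COC(=O)C1
F12 | step 15 | (3R)-3-(tert-butyldimethylsilyloxy)-3-[(3S)-5-oxooxolan-3-yl]propanal | O=CC[C@@H](O[Si](C)(C)C(C)(C)C)[C@@H]1COC(=O)C1
F13 | step 15 | (4S)-4-[(1R)-4,4-dibromo-1-(tert-butyldimethylsilyloxy)but-3-en-1-yl]oxolan-2-one | BrC(Br)=CC[C@@H](O[Si](C)(C)C(C)(C)C)[C@@H]1COC(=O)C1
F14 | step 15 | (Z)-vinyl bromide: 30 with Br in place of the C13 CH2OH group and the C16 oxygen as tert-butyldimethylsilyl ether | CC1=C(CC/C(Br)=C/C[C@@H](O[Si](C)(C)C(C)(C)C)[C@@H]3COC(=O)C3)[C@@]2(C)CCCC(C)(C)[C@H]2CC1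
F15 | step 15 | C16 tert-butyldimethylsilyl ether of 30 | CC1=C(CC/C(CO)=C/C[C@@H](O[Si](C)(C)C(C)(C)C)[C@@H]3COC(=O)C3)[C@@]2(C)CCCC(C)(C)[C@H]2CC1
A1 | alternative 1 | 4-(tert-butyldimethylsilyloxy)butanal | CC(C)(C)[Si](C)(C)OCCCC=O
A2 | alternative 1 | furan | c1ccoc1
A3 | alternative 1 | exo-6-[3-(tert-butyldimethylsilyloxy)propyl]-2,7-dioxabicyclo[3.2.0]hept-3-ene (enantiomer matching 16R,17S) | CC(C)(C)[Si](C)(C)OCCC[C@H]1O[C@@H]2OC=C[C@H]12
A4 | alternative 2 | acyclic mixed diisopropylsilylene diether (identical with 28) | CC1=C(CCC(=C)CO[Si](C(C)C)(C(C)C)O[C@H](CC=C)[C@@H]3COC(=O)C3)[C@@]2(C)CCCC(C)(C)[C@H]2CC1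
A5 | alternative 2 | eight-membered cyclic silyl diether of the target (identical with 29) | CC1=C(CC/C3=C/C[C@H]([C@@H]4COC(=O)C4)O[Si](C(C)C)(C(C)C)OC3)[C@@]2(C)CCCC(C)(C)[C@H]2CC1
A6 | alternative 3 | (4R)-4-benzyl-3-[(2E)-9-(tert-butyldimethylsilyloxymethyl)-4,4,8,10-tetramethylundeca-2,8,10-trienoyl]oxazolidin-2-one, tether cis to C8 across C9=C10 | C=C(C)/C(CO[Si](C)(C)C(C)(C)C)=C(/C)CCCC(C)(C)/C=C/C(=O)N1C(=O)OC[C@H]1Cc1ccccc1
A7 | alternative 3 | cis-fused octalin imide with the auxiliary acyl group on C6 | CC1=C(CO[Si](C)(C)C(C)(C)C)[C@@]2(C)CCCC(C)(C)[C@H]2[C@@H](C1)C(=O)N1C(=O)OC[C@H]1Cc1ccccc1
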